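100 is F, the charged Ej divided by the charged Ek; if each Ek begins one chain, the average chain length is F times the fraction of the charged Ej that stands as Wu.

Minutes of the meeting on the dawn and autumn flasks. Ej is the monomer, Wu the monomer in chains, and Ek the initiator.

common to all: Ej 0.010 M

|  | Ek | remark | time |
|---|---|---|---|
| west | 140 µM | run made earlier |  |
| south-west | 220 µM | run made earlier |  |
| dawn | 100 µM |  | 2.0 min |
| autumn | 100 µM |  | 0.50 min |

| run | time / s | Wu / % | Ej / % |
|---|---|---|---|
| west | 30.0 | 27 | 74 |
| west | 60.0 | 38 | 62 |
| west | 90.0 | 42 | 58 |
| west | 120 | 50 | 54 |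
| south-west | 15.0 | 25 | 78 |
| south-west | 40.0 | 41 | 58 |
| south-west | 80.0 | 51 | 52 |
| south-west | 120 | 54 | 49 |

(each reading ± 1.5 percentage points)

- the average divides the monomer in chains by the number of chains begun, living and dead together
- the earlier runs do not show the number of chains; that part of a forecast is a guess

- which of the two ends with the longer chains by the average number of monomer units in a chain (chains begun, living or dead) ("neither" if they lie within 10 %) (dawn / autumn / neither)
- average number of monomer units in a chain (chains begun, living or dead) at the end, dawn
- average number of monomer units in a chain (chains begun, living or dead) at the end, autumn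

The reader of the earlier runs proposed to compare flasks by Ek·t, the product of Ek charged and time. She took west at 90.0 s, where Ek·t is 12600 µM·s, close to dawn's 12000 µM·s. Wu read 42 % there, so she put dawn at 42.0 units. For autumn she took south-west at 15.0 s, with Wu at 25 %. She scaled that reading in proportion to Ek·t and got 22.7 units. She warned that F rests on a guess, since the earlier runs do not show the number of chains.

The forecaster made the same guess: “I assume one chain per initiator”. The forecast named dawn as the longer, with 44 for dawn and 21 for autumn. Its dawn value stood higher than hers, and its autumn value lower.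

    Wu + Ly → Ej + Ly, rate k1*[Ly] as long as [Wu] is above zero (k = 0.759 /s)
    Ly → Aj (k = 0.00714 /s)
    Ej + Ly → Wu + Ly, rate k3*[Ly]*[Ej] (k = 173 /M/s)
    Ej + Ek → Ly + Wu (k = 114 /M/s)

The flask gives dawn as the longer, 42.4 against 21.2 for autumn. In dawn, Ek stood at 0 % of its charge by 1.00 min, and growth and its reverse ran on the living ends Ly while Ly turned into Aj. At 2.00 min, dawn held Ly 4.27 × 10⁻⁵ M and Aj 5.73 × 10⁻⁵ M, together 100 µM of chains, with Wu at 42.4 %, and its length equals F times Wu. A neighbour flask, autumn with 0.025 M of Ej, has F of 250 and Wu at 30.8 %, and its length is 76.9.

The runs are simulated on assumed constants, and the scatter is random.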